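One question is asked, of 3 flasks: how much first product stands after 1.0 h.

the same everywhere: starting material 0.20 M
- eta: partner 0.12 M; run made earlier
- zeta: partner 0.23 M; run made earlier
- epsilon: partner 0.46 M; run made earlier
- south-east: partner 0.100 M; time 1.0 h
- north-east: partner 0.400 M; time 1.0 h
- south: partner 0.500 M; time 1.0 h

- eta (time / min: first product / %): 4.00: 7.9; 10.0: 12.7; 20.0: 12.8; 30.0: 9.9; 40.0: 11.1
- zeta (time / min: first product / %): 4.00: 15.9; 10.0: 18.4; 20.0: 17.9; 30.0: 17.6; 40.0: 18.3
- epsilon (time / min: first product / %): 4.00: 21.4; 10.0: 22.9; 20.0: 21.5; 30.0: 24.2; 40.0: 23.0

(each reading ± 1 percentage point)

1. final first product, as a percentage of the starting material charged, for each flask in turn (south-east, north-east, south)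

- steps that have been proposed: starting material + partner -> first product; starting material + partner -> other mono adduct; partner + first product -> double product; partner + other mono adduct -> double product; partner -> decomposed reagent; first product <-> isomer of the product

From 10.0 min to 40.0 min the readings of each run stay level within their scatter, so each run can be read as one plateau: 11.6% in eta, 18.1% in zeta and 22.9% in epsilon. Between eta and zeta, 0.584 M⁻¹ is the marginal yield, the fraction of the starting material charged gained as first product per molar of partner added. But between zeta and epsilon it reads only 0.211 M⁻¹, less than before, so the plateau curve bends downward. Such a curve lies above its chord between two runs and below that chord's extension outside them. My own reckoning therefore puts south-east at or below 10.5%, north-east at or above 21.6% and south at or below 23.7%.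

The forecast gives 10%, 22.3% and 23.5%, holding that “the partner must die quickly”.

    starting material + partner → first product (k = 0.0180 M⁻¹ s⁻¹)
    starting material + partner → other mono adduct (k = 0.00140 M⁻¹ s⁻¹)
    partner + first product → double product (k = 0.0150 M⁻¹ s⁻¹)
    partner + other mono adduct → double product (k = 1.80 × 10⁻⁴ M⁻¹ s⁻¹)
    partner → decomposed reagent (k = 0.00330 s⁻¹)
    first product ⇌ isomer of the product (K = 1.20, k = 0.0610 s⁻¹)

The flasks give 9.85% in south-east, 23.2% in north-east and 23.5% in south, so the marginal yield reads 0.445 M⁻¹ from south-east to north-east and falls to 0.0300 M⁻¹ from north-east to south. Leaving the isomer of the product out of the count, the rate of the step from starting material to first product over the rate of the step from first product to double product, in which partner cancels, stands on the amounts at the end at 1.41 in north-east and at 0.936 in south.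

The data come from a simulation for an exercise, noise included.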